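**Retrosynthetic overview**

1. The strategy rests on the pyranone ring (O1, C2, C3, C4, C4a, C8a) of the flavonol: C4 is a lone carbonyl carbon between the A-ring carbon C4a and the C3–C2 pair, C2 carries the B ring, and O1 sits on C8a ortho to C4a.
2. Key disconnection: C4a–C4, C4–C3 and O1–C2 are cut together, giving o-iodophenol 8 (C4a–I, C8a–OH), carbon monoxide 21 (C4) and aryl alkyne 20 (C3≡C2–Ar). The C3 hydroxyl is added afterwards by C3 metalation, borylation and oxidation, and the two silyl ethers are cleaved last.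
3. Iodophenol 8: aldehyde 1 → TIPS ether → Baeyer–Villiger oxidation and methanolysis → MOM ether → directed ortho-lithiation and iodination between OMOM and OMe → MOM removal.
4. Alkyne 20: acid 9 → Weinreb amide → isopropenyl ketone → CBS reduction (sets the only stereocentre, R) → TBS ether → Sonogashira coupling with trimethylsilylacetylene → C-desilylation.
5. Ring order: rings A and B come from the starting materials; the pyranone ring C is the only ring formed (step 12).

Key step: step 12

Assumption (remark on the chemistry): direct electrophilic iodination of phenol 4 would have to choose between two electronically near-equivalent ortho positions on sterics alone, so the iodine is placed by directed ortho-lithiation of the MOM ether. The aldehyde-to-phenol conversion is run as a peracid Baeyer–Villiger (Dakin-type) oxidation, because the aldehyde has no free ortho or para hydroxyl and the aryl silyl ether would not tolerate alkaline peroxide.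

**Route**

Step 1
Reactants: 1 3-hydroxy-4,5-dimethoxybenzaldehyde
Product: 2 3,4-dimethoxy-5-(triisopropylsilyloxy)benzaldehyde
Conditions: TIPSCl, imidazole, DMF, rt
Reagents that add atoms: triisopropylsilyl chloride, CC(C)[Si](Cl)(C(C)C)C(C)C
Why: Imidazole-promoted O-silylation of the only hydroxyl gives a bulky, non-coordinating aryl TIPS ether that later shields its ortho C–H from lithiation and is removed by fluoride at the end.

Step 2
Reactants: 2 3,4-dimethoxy-5-(triisopropylsilyloxy)benzaldehyde
Product: 4 3,4-dimethoxy-5-(triisopropylsilyloxy)phenol, via aryl formate 3 (not isolated)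
Conditions: mCPBA, CH2Cl2, 0 °C to rt; Na2S2O3 wash; then Et3N (cat.), MeOH, rt
Reagents that add atoms: 3-chloroperoxybenzoic acid (mCPBA), O=C(OO)c1cccc(Cl)c1
Why: Baeyer–Villiger (Dakin-type) oxidation, in which the electron-rich aryl group migrates in preference to hydride, followed by methanolysis of the formate under conditions too mild to cleave the aryl TIPS ether.

Step 3
Reactants: 4 3,4-dimethoxy-5-(triisopropylsilyloxy)phenol
Product: 5 1,2-dimethoxy-5-(methoxymethoxy)-3-(triisopropylsilyloxy)benzene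
Conditions: MOMCl, iPr2NEt, CH2Cl2, 0 °C to rt
Reagents that add atoms: chloromethyl methyl ether, COCCl
Why: O-Alkylation of the phenol installs a MOM acetal, a strong directing group for ortho-metalation.

Step 4
Reactants: 5 1,2-dimethoxy-5-(methoxymethoxy)-3-(triisopropylsilyloxy)benzene
Product: 7 2-iodo-3,4-dimethoxy-1-(methoxymethoxy)-5-(triisopropylsilyloxy)benzene, via aryllithium 6 (not isolated)
Conditions: n-BuLi, THF, 0 °C; then I2, THF, −78 °C to rt
Reagents that add atoms: iodine, II
Why: Directed ortho-metalation: butyllithium is held by the MOM acetal and the neighbouring methoxy group, so the C–H between them is removed while the other ortho site, flanked by the bulky non-coordinating OTIPS group, is left alone, and iodine traps the aryllithium.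

Step 5
Reactants: 7 2-iodo-3,4-dimethoxy-1-(methoxymethoxy)-5-(triisopropylsilyloxy)benzene
Product: 8 2-iodo-3,4-dimethoxy-5-(triisopropylsilyloxy)phenol
Conditions: HCl (cat.), MeOH/THF, 40 °C
Reagents that add atoms: none
Why: Acid-catalysed acetal exchange with methanol removes the MOM group, while the aryl TIPS ether and the aryl iodide should tolerate dilute methanolic HCl.

Step 6
Reactants: 9 2-(5-bromo-2-methoxyphenyl)acetic acid
Product: 11 2-(5-bromo-2-methoxyphenyl)-N-methoxy-N-methylacetamide, via acyl imidazolide 10 (not isolated)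
Conditions: CDI, CH2Cl2, rt; then MeNHOMe·HCl, rt
Reagents that add atoms: N,O-dimethylhydroxylamine hydrochloride, CNOC.Cl
Why: Amide coupling through the acyl imidazolide gives the Weinreb amide without touching the aryl bromide.

Step 7
Reactants: 11 2-(5-bromo-2-methoxyphenyl)-N-methoxy-N-methylacetamide, 12 isopropenylmagnesium bromide
Product: 14 1-(5-bromo-2-methoxyphenyl)-3-methylbut-3-en-2-one, via magnesium hemiaminal chelate 13 (not isolated)
Conditions: THF, −20 to 0 °C; inverse quench into cold 1 M HCl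
Reagents that add atoms: none
Why: Weinreb ketone synthesis: the five-membered magnesium chelate resists a second addition and releases the enone only on the acidic inverse quench, which also protonates the liberated hydroxylamine before it can add to the enone.

Step 8
Reactants: 14 1-(5-bromo-2-methoxyphenyl)-3-methylbut-3-en-2-one
Product: 16 (2R)-1-(5-bromo-2-methoxyphenyl)-3-methylbut-3-en-2-ol, via catecholboryl ether 15 (not isolated)
Conditions: (S)-Me-CBS (20 mol%), catecholborane, toluene, −78 °C; then MeOH, aq. NaOH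
Reagents that add atoms: none
Why: Corey–Bakshi–Shibata reduction: the ketone binds the (S)-oxazaborolidine with its larger isopropenyl group (sp2, α-branched, against the primary CH2Ar) away from the catalyst, so hydride reaches the face that gives the (R)-alcohol, as acetophenone gives (R)-1-phenylethanol, and catecholborane at −78 °C should leave the alkene unhydroborated.

Step 9
Reactants: 16 (2R)-1-(5-bromo-2-methoxyphenyl)-3-methylbut-3-en-2-ol
Product: 17 {[(2R)-1-(5-bromo-2-methoxyphenyl)-3-methylbut-3-en-2-yl]oxy}(tert-butyl)dimethylsilane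
Conditions: TBSCl, imidazole, DMF, rt to 40 °C
Reagents that add atoms: tert-butyldimethylsilyl chloride, CC(C)(C)[Si](C)(C)Cl
Why: O-Silylation of the secondary allylic alcohol gives a TBS ether that is inert to Pd/amine, carbonate in methanol and LDA, and leaves the stereocentre untouched.

Step 10
Reactants: 17 {[(2R)-1-(5-bromo-2-methoxyphenyl)-3-methylbut-3-en-2-yl]oxy}(tert-butyl)dimethylsilane, 18 trimethylsilylacetylene
Product: 19 tert-butyl{[(2R)-1-{2-methoxy-5-[(trimethylsilyl)ethynyl]phenyl}-3-methylbut-3-en-2-yl]oxy}dimethylsilane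
Conditions: Pd(PhCN)2Cl2, P(t-Bu)3·HBF4, CuI, iPr2NH, dioxane, rt to 45 °C
Reagents that add atoms: none
Why: Sonogashira coupling, in which the bulky electron-rich phosphine allows oxidative addition into the electron-rich aryl bromide (para to OMe) near room temperature.

Step 11
Reactants: 19 tert-butyl{[(2R)-1-{2-methoxy-5-[(trimethylsilyl)ethynyl]phenyl}-3-methylbut-3-en-2-yl]oxy}dimethylsilane
Product: 20 tert-butyl{[(2R)-1-(5-ethynyl-2-methoxyphenyl)-3-methylbut-3-en-2-yl]oxy}dimethylsilane
Conditions: K2CO3 (cat.), MeOH/THF, rt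
Reagents that add atoms: none
Why: Methoxide-mediated cleavage of the C(sp)–Si bond frees the terminal alkyne, while the alkyl TBS ether is stable to carbonate in methanol.

Step 12
Reactants: 8 2-iodo-3,4-dimethoxy-5-(triisopropylsilyloxy)phenol, 20 tert-butyl{[(2R)-1-(5-ethynyl-2-methoxyphenyl)-3-methylbut-3-en-2-yl]oxy}dimethylsilane, 21 carbon monoxide
Product: 24 2-{3-[(2R)-2-(tert-butyldimethylsilyloxy)-3-methylbut-3-enyl]-4-methoxyphenyl}-5,6-dimethoxy-7-(triisopropylsilyloxy)-4H-chromen-4-one, via o-hydroxyaryl ynone 22 (not isolated), via enaminone 23 (not isolated)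
Conditions: PdCl2(dppf) (5 mol%), CO (20 bar), Et2NH (solvent), 100 °C, no copper
Reagents that add atoms: none
Why: Pd(0) inserts into the C–I bond of 8, CO inserts to give the aroyl–Pd(II) species, and amine-assisted transfer of the acetylide of 20 followed by reductive elimination forms C4a–C4 and C4–C3 in ynone 22; Et2NH then adds to the ynone β-carbon to give enaminone 23, and the C8a phenol oxygen displaces the amine at that carbon to form O1–C2. The closest known reaction type is the Pd-catalysed carbonylative Sonogashira coupling of o-iodophenols with terminal alkynes with in situ cyclisation to flavones. The pyranone ring closes in the 6-endo mode, by addition–elimination (6-endo-trig) on the enaminone. No stereocentre is formed, and the remote (R)-silyloxy centre of 20 lies outside every bond-forming event. Two selectivities are needed: CO insertion must precede alkynyl transfer (otherwise the diarylalkyne closes to a benzofuran), which the copper-free conditions and CO pressure secure, and closure must be 6-endo and not 5-exo to the aurone, which the secondary amine secures by turning the ynone into an enaminone whose only electrophilic carbon is C2. The iodide is the only halide present, and oxidative addition into it should stay fast although the ring is electron-rich and the iodine is flanked by OH and OMe.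

Step 13
Reactants: 24 2-{3-[(2R)-2-(tert-butyldimethylsilyloxy)-3-methylbut-3-enyl]-4-methoxyphenyl}-5,6-dimethoxy-7-(triisopropylsilyloxy)-4H-chromen-4-one
Product: 27 2-{3-[(2R)-2-(tert-butyldimethylsilyloxy)-3-methylbut-3-enyl]-4-methoxyphenyl}-3-hydroxy-5,6-dimethoxy-7-(triisopropylsilyloxy)-4H-chromen-4-one, via 3-lithioflavone 25 (not isolated), via C3 dimethyl boronate 26 (not isolated)
Conditions: LDA, THF, −78 °C; B(OMe)3, −78 °C to rt; AcOH, 30% H2O2, 0 °C to rt
Reagents that add atoms: hydrogen peroxide, OO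
Why: Carbonyl-directed C3 lithiation of the flavone (the C3–H is the most acidic proton once both hydroxyls are silylated), borate capture and boronate oxidation with C-to-O migration give the flavonol, and aqueous H2O2/AcOH should not epoxidise the isopropenyl group.

Step 14
Reactants: 27 2-{3-[(2R)-2-(tert-butyldimethylsilyloxy)-3-methylbut-3-enyl]-4-methoxyphenyl}-3-hydroxy-5,6-dimethoxy-7-(triisopropylsilyloxy)-4H-chromen-4-one
Product: 29 3,7-dihydroxy-2-{3-[(2R)-2-hydroxy-3-methylbut-3-enyl]-4-methoxyphenyl}-5,6-dimethoxy-4H-chromen-4-one, via 7-hydroxy TBS ether 28 (not isolated)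
Conditions: TBAF, AcOH, THF, 0 °C to rt
Reagents that add atoms: none
Why: Fluoride-mediated desilylation cleaves the aryl TIPS ether first and the hindered secondary TBS ether more slowly, while the acetic acid buffer keeps the air-sensitive flavonol from standing as its anion; the stereocentre is not involved.

**Compound list**

1 | 3-hydroxy-4,5-dimethoxybenzaldehyde | COc1cc(C=O)cc(O)c1OC | starting material
2 | 3,4-dimethoxy-5-(triisopropylsilyloxy)benzaldehyde | COc1cc(C=O)cc(O[Si](C(C)C)(C(C)C)C(C)C)c1OC | intermediate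
3 | 3,4-dimethoxy-5-(triisopropylsilyloxy)phenyl formate (aryl formate, not isolated) | O=COc1cc(OC)c(OC)c(O[Si](C(C)C)(C(C)C)C(C)C)c1 | intermediate
4 | 3,4-dimethoxy-5-(triisopropylsilyloxy)phenol | Oc1cc(OC)c(OC)c(O[Si](C(C)C)(C(C)C)C(C)C)c1 | intermediate
5 | 1,2-dimethoxy-5-(methoxymethoxy)-3-(triisopropylsilyloxy)benzene | COCOc1cc(OC)c(OC)c(O[Si](C(C)C)(C(C)C)C(C)C)c1 | intermediate
6 | [2,3-dimethoxy-6-(methoxymethoxy)-4-(triisopropylsilyloxy)phenyl]lithium (aryllithium, not isolated) | [Li]c1c(OCOC)cc(O[Si](C(C)C)(C(C)C)C(C)C)c(OC)c1OC | intermediate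
7 | 2-iodo-3,4-dimethoxy-1-(methoxymethoxy)-5-(triisopropylsilyloxy)benzene | Ic1c(OCOC)cc(O[Si](C(C)C)(C(C)C)C(C)C)c(OC)c1OC | intermediate
8 | 2-iodo-3,4-dimethoxy-5-(triisopropylsilyloxy)phenol | Oc1cc(O[Si](C(C)C)(C(C)C)C(C)C)c(OC)c(OC)c1I | intermediate
9 | 2-(5-bromo-2-methoxyphenyl)acetic acid | COc1ccc(Br)cc1CC(=O)O | starting material
10 | 2-(5-bromo-2-methoxyphenyl)-1-(imidazol-1-yl)ethanone (acyl imidazolide, not isolated) | COc1ccc(Br)cc1CC(=O)n2ccnc2 | intermediate
11 | 2-(5-bromo-2-methoxyphenyl)-N-methoxy-N-methylacetamide | COc1ccc(Br)cc1CC(=O)N(C)OC | intermediate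
12 | isopropenylmagnesium bromide | C=C(C)[Mg]Br | starting material
13 | bromomagnesium 1-(5-bromo-2-methoxyphenyl)-2-[methoxy(methyl)amino]-3-methylbut-3-en-2-olate (chelated tetrahedral adduct, not isolated) | C=C(C)C(Cc1cc(Br)ccc1OC)(O[Mg]Br)N(C)OC | intermediate
14 | 1-(5-bromo-2-methoxyphenyl)-3-methylbut-3-en-2-one | C=C(C)C(=O)Cc1cc(Br)ccc1OC | intermediate
15 | 2-{[(2R)-1-(5-bromo-2-methoxyphenyl)-3-methylbut-3-en-2-yl]oxy}-1,3,2-benzodioxaborole (catecholboryl ether, not isolated) | C=C(C)[C@H](OB1Oc2ccccc2O1)Cc3cc(Br)ccc3OC | intermediate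
16 | (2R)-1-(5-bromo-2-methoxyphenyl)-3-methylbut-3-en-2-ol | C=C(C)[C@H](O)Cc1cc(Br)ccc1OC | intermediate
17 | {[(2R)-1-(5-bromo-2-methoxyphenyl)-3-methylbut-3-en-2-yl]oxy}(tert-butyl)dimethylsilane | C=C(C)[C@H](O[Si](C)(C)C(C)(C)C)Cc1cc(Br)ccc1OC | intermediate
18 | trimethylsilylacetylene | C#C[Si](C)(C)C | starting material
19 | tert-butyl{[(2R)-1-{2-methoxy-5-[(trimethylsilyl)ethynyl]phenyl}-3-methylbut-3-en-2-yl]oxy}dimethylsilane | C=C(C)[C@H](O[Si](C)(C)C(C)(C)C)Cc1cc(C#C[Si](C)(C)C)ccc1OC | intermediate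
20 | tert-butyl{[(2R)-1-(5-ethynyl-2-methoxyphenyl)-3-methylbut-3-en-2-yl]oxy}dimethylsilane | C=C(C)[C@H](O[Si](C)(C)C(C)(C)C)Cc1cc(C#C)ccc1OC | intermediate
21 | carbon monoxide | [C-]#[O+] | starting material
22 | 3-{3-[(2R)-2-(tert-butyldimethylsilyloxy)-3-methylbut-3-enyl]-4-methoxyphenyl}-1-[6-hydroxy-2,3-dimethoxy-4-(triisopropylsilyloxy)phenyl]prop-2-yn-1-one (o-hydroxyaryl ynone, not isolated) | C=C(C)[C@H](O[Si](C)(C)C(C)(C)C)Cc1cc(C#CC(=O)c2c(O)cc(O[Si](C(C)C)(C(C)C)C(C)C)c(OC)c2OC)ccc1OC | intermediate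
23 | 3-{3-[(2R)-2-(tert-butyldimethylsilyloxy)-3-methylbut-3-enyl]-4-methoxyphenyl}-3-(diethylamino)-1-[6-hydroxy-2,3-dimethoxy-4-(triisopropylsilyloxy)phenyl]prop-2-en-1-one (enaminone, alkene geometry not defined, not isolated) | C=C(C)[C@H](O[Si](C)(C)C(C)(C)C)Cc1cc(C(=CC(=O)c2c(O)cc(O[Si](C(C)C)(C(C)C)C(C)C)c(OC)c2OC)N(CC)CC)ccc1OC | intermediate
24 | 2-{3-[(2R)-2-(tert-butyldimethylsilyloxy)-3-methylbut-3-enyl]-4-methoxyphenyl}-5,6-dimethoxy-7-(triisopropylsilyloxy)-4H-chromen-4-one | C=C(C)[C@H](O[Si](C)(C)C(C)(C)C)Cc1cc(-c2cc(=O)c3c(OC)c(OC)c(O[Si](C(C)C)(C(C)C)C(C)C)cc3o2)ccc1OC | intermediate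
25 | 3-lithio derivative of 24 (not isolated) | C=C(C)[C@H](O[Si](C)(C)C(C)(C)C)Cc1cc(-c2oc3cc(O[Si](C(C)C)(C(C)C)C(C)C)c(OC)c(OC)c3c(=O)c2[Li])ccc1OC | intermediate
26 | dimethyl boronate at C3 of 24 (not isolated) | C=C(C)[C@H](O[Si](C)(C)C(C)(C)C)Cc1cc(-c2oc3cc(O[Si](C(C)C)(C(C)C)C(C)C)c(OC)c(OC)c3c(=O)c2B(OC)OC)ccc1OC | intermediate
27 | 2-{3-[(2R)-2-(tert-butyldimethylsilyloxy)-3-methylbut-3-enyl]-4-methoxyphenyl}-3-hydroxy-5,6-dimethoxy-7-(triisopropylsilyloxy)-4H-chromen-4-one | C=C(C)[C@H](O[Si](C)(C)C(C)(C)C)Cc1cc(-c2oc3cc(O[Si](C(C)C)(C(C)C)C(C)C)c(OC)c(OC)c3c(=O)c2O)ccc1OC | intermediate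
28 | 2-{3-[(2R)-2-(tert-butyldimethylsilyloxy)-3-methylbut-3-enyl]-4-methoxyphenyl}-3,7-dihydroxy-5,6-dimethoxy-4H-chromen-4-one (not isolated) | C=C(C)[C@H](O[Si](C)(C)C(C)(C)C)Cc1cc(-c2oc3cc(O)c(OC)c(OC)c3c(=O)c2O)ccc1OC | intermediate
29 | 3,7-dihydroxy-2-{3-[(2R)-2-hydroxy-3-methylbut-3-enyl]-4-methoxyphenyl}-5,6-dimethoxy-4H-chromen-4-one (CNP0264719.1) | C=C(C)[C@H](O)Cc1cc(-c2oc3cc(O)c(OC)c(OC)c3c(=O)c2O)ccc1OC | target

**Step count and risks**

Total step count: 14 (steps 1–5 to iodophenol 8, steps 6–11 to alkyne 20, steps 12–14 after convergence).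
Longest linear sequence: 9 steps (9 → 29, steps 6–14).

Steps most likely to fail:

1. Step 12 (carbonylative annulation).
   - What may go wrong: on the electron-rich aryl–palladium intermediate flanked by OH and OMe, CO insertion may be slower than alkynyl transfer, so that direct coupling and closure to a 2-arylbenzofuran compete; the aryl silyl ether may also erode in the hot amine.
   - Fallback (stepwise ynone assembly without CO), setting out from 5 and 20: lithiation of 5 as in step 4 (aryllithium 6) and a DMF quench should give 2,3-dimethoxy-6-(methoxymethoxy)-4-(triisopropylsilyloxy)benzaldehyde F1. Alkyne 20 is deprotonated with n-BuLi (THF, −78 °C) to its lithium acetylide F2, which adds to F1 to give the propargylic alcohol F3 (both carbinol epimers; the centre is destroyed in the next operation). MnO2 in CH2Cl2 should oxidise F3 to the MOM-protected ynone F4. TMSOTf/2,2'-bipyridyl in CH2Cl2 followed by water, a mild non-protic method for aromatic MOM ethers that is expected to spare the silyl ethers, unmasks the phenol to give ynone 22. Et2NH in EtOH then closes 22 through enaminone 23 to flavone 24, where the route is rejoined.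

2. Step 13 (C3 hydroxylation).
   - What may go wrong: the 3-lithio species 25 may be lost before boron capture, by proton return or by fragmentation to the ynone phenoxide on warming, and the hindered borate may protodeboronate instead of oxidising.
   - Fallback (halogenation, then catalytic borylation), setting out from 24: the lithio species 25 is quenched at −78 °C with iodine, a fast and irreversible trap, to give the 3-iodoflavone F5. Miyaura borylation (B2pin2, PdCl2(dppf), KOAc, dioxane, 80 °C) should convert F5 into the isolable pinacol boronate F6. Mild perborate oxidation (NaBO3·4H2O, THF/H2O, rt) then gives flavonol 27, where the route is rejoined.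

3. Step 8 (CBS reduction).
   - What may go wrong: facial discrimination between the isopropenyl and CH2Ar groups may be too weak to give a useful enantiomeric excess, and the borane may add to the alkene.

Further compounds
F1 | step 12 | 2,3-dimethoxy-6-(methoxymethoxy)-4-(triisopropylsilyloxy)benzaldehyde | O=Cc1c(OCOC)cc(O[Si](C(C)C)(C(C)C)C(C)C)c(OC)c1OC
F2 | step 12 | lithium acetylide of 20 | C=C(C)[C@H](O[Si](C)(C)C(C)(C)C)Cc1cc(C#C[Li])ccc1OC
F3 | step 12 | 3-{3-[(2R)-2-(tert-butyldimethylsilyloxy)-3-methylbut-3-enyl]-4-methoxyphenyl}-1-[2,3-dimethoxy-6-(methoxymethoxy)-4-(triisopropylsilyloxy)phenyl]prop-2-yn-1-ol (both carbinol epimers) | C=C(C)[C@H](O[Si](C)(C)C(C)(C)C)Cc1cc(C#CC(O)c2c(OCOC)cc(O[Si](C(C)C)(C(C)C)C(C)C)c(OC)c2OC)ccc1OC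
F4 | step 12 | 3-{3-[(2R)-2-(tert-butyldimethylsilyloxy)-3-methylbut-3-enyl]-4-methoxyphenyl}-1-[2,3-dimethoxy-6-(methoxymethoxy)-4-(triisopropylsilyloxy)phenyl]prop-2-yn-1-one | C=C(C)[C@H](O[Si](C)(C)C(C)(C)C)Cc1cc(C#CC(=O)c2c(OCOC)cc(O[Si](C(C)C)(C(C)C)C(C)C)c(OC)c2OC)ccc1OC
F5 | step 13 | 2-{3-[(2R)-2-(tert-butyldimethylsilyloxy)-3-methylbut-3-enyl]-4-methoxyphenyl}-3-iodo-5,6-dimethoxy-7-(triisopropylsilyloxy)-4H-chromen-4-one | C=C(C)[C@H](O[Si](C)(C)C(C)(C)C)Cc1cc(-c2oc3cc(O[Si](C(C)C)(C(C)C)C(C)C)c(OC)c(OC)c3c(=O)c2I)ccc1OC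
F6 | step 13 | 2-{3-[(2R)-2-(tert-butyldimethylsilyloxy)-3-methylbut-3-enyl]-4-methoxyphenyl}-5,6-dimethoxy-3-(4,4,5,5-tetramethyl-1,3,2-dioxaborolan-2-yl)-7-(triisopropylsilyloxy)-4H-chromen-4-one | C=C(C)[C@H](O[Si](C)(C)C(C)(C)C)Cc1cc(-c2oc3cc(O[Si](C(C)C)(C(C)C)C(C)C)c(OC)c(OC)c3c(=O)c2B4OC(C)(C)C(C)(C)O4)ccc1OC
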